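**Retrosynthetic overview**

1. Working ring numbering: N1 (lactam N), C2 (C=O), C3, C4 (R, nonyl), N5, C6–C8, N9, C10–C13, N14, C15–C17. The plan rests on C10 of the 17-membered ring, a lone CH2 joining N9 to the C11–C13 chain that ends at N14; this is what an amine, formaldehyde and an N-propargyl group leave behind.
2. Target ⇐ nosyl removal, alkyne saturation, N9 debenzylation ⇐ 17-membered 11-yne (N5 and N14 nosyl, N9 benzyl) ⇐ copper-catalysed alkyne Mannich (A3) ring closure forming N9–C10 and C10–C11 from an open-chain secondary amine/terminal alkyne and formaldehyde. This is the only ring, and it is formed in that step.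
3. Open chain ⇐ N5–C6 by Fukuyama–Mitsunobu alkylation with a Boc/benzyl-protected 3-aminopropanol, and N1–C2 by amide coupling of N-nosyl (R)-3-aminododecanoic acid with H2N(CH2)3N(Ns)CH2C≡CH.
4. C4 ⇐ aza-Michael addition of lithium (R)-N-benzyl-N-(1-phenylethyl)amide to tert-butyl (E)-dodec-2-enoate.

Key step: step 13

Remark: tert-butyl (3-aminopropyl)carbamate and (R)-N-benzyl-1-phenylethanamine are taken as commercial. Ring compounds are named with the working numbering above (the systematic name of the target would be (8R)-8-nonyl-1,5,9,13-tetraazacycloheptadecan-6-one). Ns = 2-nitrophenylsulfonyl.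

**Route**

Step 1
Reactants: 1 (E)-dodec-2-enoic acid
Product: 2 tert-butyl (E)-dodec-2-enoate
Conditions: tert-butyl 2,2,2-trichloroacetimidate, BF3·OEt2 (cat.), cyclohexane/CH2Cl2, 0 °C to rt
Reagents that add atoms: tert-butyl 2,2,2-trichloroacetimidate, CC(C)(C)OC(=N)C(Cl)(Cl)Cl
Why: Acid-catalysed tert-butyl transfer from the imidate to the carboxylic acid (imidate esterification) should give the ester without touching the E-alkene.

Step 2
Reactants: 2 tert-butyl (E)-dodec-2-enoate; 3 (R)-N-benzyl-1-phenylethanamine
Product: 6 tert-butyl (3R)-3-[benzyl[(1R)-1-phenylethyl]amino]dodecanoate, via lithium (R)-benzyl(1-phenylethyl)amide 4 (not isolated), via lithium enolate of the adduct 5 (not isolated)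
Conditions: 3, n-BuLi, THF, −78 °C; then 2, −78 °C; sat. aq NH4Cl
Reagents that add atoms: none
Why: Asymmetric aza-Michael addition of a chiral lithium amide to an (E)-enoate, in which the (R)-1-phenylethyl group on nitrogen blocks one face of the s-cis enoate so that a β-alkyl tert-butyl enoate should give the 3R centre (the future C4) with high diastereoselectivity, while the bulky ester suppresses 1,2-addition.

Step 3
Reactants: 6 tert-butyl (3R)-3-[benzyl[(1R)-1-phenylethyl]amino]dodecanoate
Product: 7 tert-butyl (3R)-3-aminododecanoate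
Conditions: H2 (5 bar), Pd(OH)2/C, MeOH/AcOH, rt; aq NaHCO3 work-up
Reagents that add atoms: none
Why: Catalytic hydrogenolysis cleaves the two benzylic C–N bonds, whereas the non-benzylic C3–N bond, the stereocentre and the tert-butyl ester are not affected.

Step 4
Reactants: 7 tert-butyl (3R)-3-aminododecanoate
Product: 8 tert-butyl (3R)-3-[(2-nitrophenyl)sulfonylamino]dodecanoate
Conditions: 2-nitrobenzenesulfonyl chloride, Et3N, CH2Cl2, 0 °C to rt
Reagents that add atoms: 2-nitrobenzenesulfonyl chloride, O=S(=O)(Cl)c1ccccc1[N+](=O)[O-]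
Why: Sulfonylation of the primary amine installs the nosyl group, which both protects N5 and makes its N–H acidic enough for the later Fukuyama–Mitsunobu alkylation.

Step 5
Reactants: 8 tert-butyl (3R)-3-[(2-nitrophenyl)sulfonylamino]dodecanoate
Product: 9 (3R)-3-[(2-nitrophenyl)sulfonylamino]dodecanoic acid
Conditions: TFA/CH2Cl2, rt; toluene azeotrope
Reagents that add atoms: none
Why: Acidolysis of the tert-butyl ester with loss of isobutene frees the acid, and the sulfonamide is stable to TFA.

Step 6
Reactants: 10 tert-butyl (3-aminopropyl)carbamate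
Product: 11 tert-butyl [3-[(2-nitrophenyl)sulfonylamino]propyl]carbamate
Conditions: 2-nitrobenzenesulfonyl chloride, Et3N, CH2Cl2, 0 °C to rt
Reagents that add atoms: 2-nitrobenzenesulfonyl chloride, O=S(=O)(Cl)c1ccccc1[N+](=O)[O-]
Why: Sulfonylation of the only free amine, which becomes N14; the carbamate nitrogen does not react.

Step 7
Reactants: 11 tert-butyl [3-[(2-nitrophenyl)sulfonylamino]propyl]carbamate; 12 propargyl bromide
Product: 13 tert-butyl [3-[(2-nitrophenyl)sulfonyl(prop-2-yn-1-yl)amino]propyl]carbamate
Conditions: K2CO3, DMF, rt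
Reagents that add atoms: none
Why: SN2 N-alkylation of the nosyl amide anion (Fukuyama alkylation) is selective because the carbamate N–H is not deprotonated by K2CO3.

Step 8
Reactants: 13 tert-butyl [3-[(2-nitrophenyl)sulfonyl(prop-2-yn-1-yl)amino]propyl]carbamate
Product: 14 N-(3-aminopropyl)-2-nitro-N-(prop-2-yn-1-yl)benzenesulfonamide hydrochloride
Conditions: HCl (4 M in dioxane), rt
Reagents that add atoms: hydrogen chloride, Cl
Why: Acidolytic Boc cleavage gives the primary amine (the future N1) as a storable hydrochloride, with sulfonamide and alkyne inert to acid.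

Step 9
Reactants: 9 (3R)-3-[(2-nitrophenyl)sulfonylamino]dodecanoic acid; 14 N-(3-aminopropyl)-2-nitro-N-(prop-2-yn-1-yl)benzenesulfonamide hydrochloride
Product: 15 (3R)-3-[(2-nitrophenyl)sulfonylamino]-N-[3-[(2-nitrophenyl)sulfonyl(prop-2-yn-1-yl)amino]propyl]dodecanamide
Conditions: EDC·HCl, HOBt, i-Pr2NEt, CH2Cl2, 0 °C to rt
Reagents that add atoms: none
Why: Carbodiimide/HOBt amide coupling forms N1–C2; the stereocentre is β to the activated carbonyl and cannot epimerise, and the sulfonamide N–H is too weak a nucleophile to compete with the primary amine.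

Step 10
Reactants: 16 3-(benzylamino)propan-1-ol
Product: 17 tert-butyl benzyl(3-hydroxypropyl)carbamate
Conditions: Boc2O, CH2Cl2, rt
Reagents that add atoms: di-tert-butyl dicarbonate, CC(C)(C)OC(=O)OC(=O)OC(C)(C)C
Why: The secondary amine is acylated by Boc2O much faster than the primary alcohol, giving the N-protected alcohol for the Mitsunobu step.

Step 11
Reactants: 15 (3R)-3-[(2-nitrophenyl)sulfonylamino]-N-[3-[(2-nitrophenyl)sulfonyl(prop-2-yn-1-yl)amino]propyl]dodecanamide; 17 tert-butyl benzyl(3-hydroxypropyl)carbamate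
Product: 18 (3R)-3-[[3-[benzyl(tert-butoxycarbonyl)amino]propyl](2-nitrophenyl)sulfonylamino]-N-[3-[(2-nitrophenyl)sulfonyl(prop-2-yn-1-yl)amino]propyl]dodecanamide
Conditions: PPh3, DIAD, THF, 0 °C to rt
Reagents that add atoms: none
Why: Fukuyama–Mitsunobu reaction, in which only the N5 nosyl amide N–H is acidic enough to be alkylated by the activated primary alcohol, so N5–C6 forms while the carboxamide N–H, the terminal alkyne and C4 stay untouched.

Step 12
Reactants: 18 (3R)-3-[[3-[benzyl(tert-butoxycarbonyl)amino]propyl](2-nitrophenyl)sulfonylamino]-N-[3-[(2-nitrophenyl)sulfonyl(prop-2-yn-1-yl)amino]propyl]dodecanamide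
Product: 19 (3R)-3-[[3-(benzylamino)propyl](2-nitrophenyl)sulfonylamino]-N-[3-[(2-nitrophenyl)sulfonyl(prop-2-yn-1-yl)amino]propyl]dodecanamide
Conditions: TFA/CH2Cl2, 0 °C to rt; sat. aq NaHCO3 work-up
Reagents that add atoms: none
Why: Acidolytic Boc cleavage frees N9 as the only basic nitrogen of the open chain, with nosyl groups, amide and alkyne stable to the acid.

Step 13
Reactants: 19 (3R)-3-[[3-(benzylamino)propyl](2-nitrophenyl)sulfonylamino]-N-[3-[(2-nitrophenyl)sulfonyl(prop-2-yn-1-yl)amino]propyl]dodecanamide; 20 formaldehyde (used as paraformaldehyde)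
Product: 22 (4R)-9-benzyl-4-nonyl-5,14-bis[(2-nitrophenyl)sulfonyl]-1,5,9,14-tetraazacycloheptadec-11-yn-2-one, via N9-methyleneiminium ion 21 (not isolated)
Conditions: (CH2O)n (3 equiv), CuBr (30 mol%), 1,4-dioxane, 70 °C, argon; 19 added by syringe pump over 12 h, final concentration 2 mM
Reagents that add atoms: none
Why: The secondary amine N9 condenses with formaldehyde to the methyleneiminium ion 21 while CuBr (monovalent copper) turns the terminal alkyne into a copper acetylide, whose carbon C11 attacks the iminium carbon, so that N9–C10 and C10–C11 form in one operation with C10 coming from formaldehyde. The closest known reaction is the copper-catalysed alkyne Mannich (A3) coupling of N-propargyl sulfonamides with secondary amines and formaldehyde, which has also been used to close large rings. The 17-membered ring closes by attack of the tethered acetylide on the iminium carbon with both iminium atoms inside the new ring (endo mode), and the four almost linear atoms C10–C13 fit without strain in a ring of this size. No stereocentre is created and C4 lies far from every reacting atom. The step needs chemoselectivity and cyclisation in preference to oligomerisation: because N1 is acylated and N5 and N14 are sulfonylated, N9 alone can condense with formaldehyde, its benzyl group makes it tertiary after coupling so it cannot react a second time, a formaldehyde iminium has no α-hydrogen for enamine formation, and slow addition at high dilution keeps the concentration of uncyclised alkyne low. Working at 70 °C under argon should avoid Crabbé-type conversion of the propargylic amine into an allene and oxidative Glaser dimerisation of the alkyne.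

Step 14
Reactants: 22 (4R)-9-benzyl-4-nonyl-5,14-bis[(2-nitrophenyl)sulfonyl]-1,5,9,14-tetraazacycloheptadec-11-yn-2-one
Product: 23 (4R)-9-benzyl-4-nonyl-1,5,9,14-tetraazacycloheptadec-11-yn-2-one
Conditions: PhSH, K2CO3, MeCN, 50 °C; acid–base extraction
Reagents that add atoms: none
Why: Fukuyama deprotection, in which thiolate attacks each nitro-activated ring at the sulfonyl-bearing carbon (nucleophilic aromatic substitution) and releases sulfur dioxide and the amine, while the unactivated internal alkyne and the lactam are inert and the extraction removes sulfur compounds before hydrogenation.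

Step 15
Reactants: 23 (4R)-9-benzyl-4-nonyl-1,5,9,14-tetraazacycloheptadec-11-yn-2-one
Product: 24 (4R)-9-benzyl-4-nonyl-1,5,9,14-tetraazacycloheptadecan-2-one
Conditions: H2 (1 atm), PtO2, EtOH, rt
Reagents that add atoms: none
Why: Heterogeneous hydrogenation over platinum should saturate the C11–C12 triple bond with little hydrogenolysis of the propargylic and allylic C–N bonds, and any partial loss of the benzyl group only anticipates the next step.

Step 16
Reactants: 24 (4R)-9-benzyl-4-nonyl-1,5,9,14-tetraazacycloheptadecan-2-one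
Product: 25 (4R)-4-nonyl-1,5,9,14-tetraazacycloheptadecan-2-one (CNP0360085.1)
Conditions: H2 (3 bar), Pd(OH)2/C, MeOH, AcOH, rt; basic ion-exchange resin to the free base
Reagents that add atoms: none
Why: Hydrogenolysis of the N-benzyl group over Pd(OH)2/C in acidic methanol frees N9; no other reducible group is left and C4 is not benzylic, so its R configuration is retained.

**Compound list**

1 | (E)-dodec-2-enoic acid | CCCCCCCCC/C=C/C(=O)O | starting material
2 | tert-butyl (E)-dodec-2-enoate | CCCCCCCCC/C=C/C(=O)OC(C)(C)C | intermediate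
3 | (R)-N-benzyl-1-phenylethanamine | C[C@@H](NCc1ccccc1)c1ccccc1 | starting material
4 | lithium (R)-benzyl(1-phenylethyl)amide | C[C@@H](N([Li])Cc1ccccc1)c1ccccc1 | intermediate
5 | lithium enolate of tert-butyl (3R)-3-[benzyl[(1R)-1-phenylethyl]amino]dodecanoate | CCCCCCCCC[C@@H](N(Cc1ccccc1)[C@H](C)c1ccccc1)C=C(O[Li])OC(C)(C)C | intermediate
6 | tert-butyl (3R)-3-[benzyl[(1R)-1-phenylethyl]amino]dodecanoate | CCCCCCCCC[C@@H](N(Cc1ccccc1)[C@H](C)c1ccccc1)CC(=O)OC(C)(C)C | intermediate
7 | tert-butyl (3R)-3-aminododecanoate | CCCCCCCCC[C@@H](N)CC(=O)OC(C)(C)C | intermediate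
8 | tert-butyl (3R)-3-[(2-nitrophenyl)sulfonylamino]dodecanoate | CCCCCCCCC[C@@H](NS(=O)(=O)c1ccccc1[N+](=O)[O-])CC(=O)OC(C)(C)C | intermediate
9 | (3R)-3-[(2-nitrophenyl)sulfonylamino]dodecanoic acid | CCCCCCCCC[C@@H](NS(=O)(=O)c1ccccc1[N+](=O)[O-])CC(=O)O | intermediate
10 | tert-butyl (3-aminopropyl)carbamate | CC(C)(C)OC(=O)NCCCN | starting material
11 | tert-butyl [3-[(2-nitrophenyl)sulfonylamino]propyl]carbamate | CC(C)(C)OC(=O)NCCCNS(=O)(=O)c1ccccc1[N+](=O)[O-] | intermediate
12 | propargyl bromide | C#CCBr | starting material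
13 | tert-butyl [3-[(2-nitrophenyl)sulfonyl(prop-2-yn-1-yl)amino]propyl]carbamate | CC(C)(C)OC(=O)NCCCN(CC#C)S(=O)(=O)c1ccccc1[N+](=O)[O-] | intermediate
14 | N-(3-aminopropyl)-2-nitro-N-(prop-2-yn-1-yl)benzenesulfonamide hydrochloride | NCCCN(CC#C)S(=O)(=O)c1ccccc1[N+](=O)[O-].Cl | intermediate
15 | (3R)-3-[(2-nitrophenyl)sulfonylamino]-N-[3-[(2-nitrophenyl)sulfonyl(prop-2-yn-1-yl)amino]propyl]dodecanamide | CCCCCCCCC[C@@H](NS(=O)(=O)c1ccccc1[N+](=O)[O-])CC(=O)NCCCN(CC#C)S(=O)(=O)c2ccccc2[N+](=O)[O-] | intermediate
16 | 3-(benzylamino)propan-1-ol | OCCCNCc1ccccc1 | starting material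
17 | tert-butyl benzyl(3-hydroxypropyl)carbamate | CC(C)(C)OC(=O)N(CCCO)Cc1ccccc1 | intermediate
18 | (3R)-3-[[3-[benzyl(tert-butoxycarbonyl)amino]propyl](2-nitrophenyl)sulfonylamino]-N-[3-[(2-nitrophenyl)sulfonyl(prop-2-yn-1-yl)amino]propyl]dodecanamide | CCCCCCCCC[C@@H](N(CCCN(Cc1ccccc1)C(=O)OC(C)(C)C)S(=O)(=O)c2ccccc2[N+](=O)[O-])CC(=O)NCCCN(CC#C)S(=O)(=O)c3ccccc3[N+](=O)[O-] | intermediate
19 | (3R)-3-[[3-(benzylamino)propyl](2-nitrophenyl)sulfonylamino]-N-[3-[(2-nitrophenyl)sulfonyl(prop-2-yn-1-yl)amino]propyl]dodecanamide | CCCCCCCCC[C@@H](N(CCCNCc1ccccc1)S(=O)(=O)c2ccccc2[N+](=O)[O-])CC(=O)NCCCN(CC#C)S(=O)(=O)c3ccccc3[N+](=O)[O-] | intermediate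
20 | formaldehyde | C=O | starting material
21 | N9-methyleneiminium ion derived from 19 | CCCCCCCCC[C@@H](N(CCC[N+](=C)Cc1ccccc1)S(=O)(=O)c2ccccc2[N+](=O)[O-])CC(=O)NCCCN(CC#C)S(=O)(=O)c3ccccc3[N+](=O)[O-] | intermediate
22 | (4R)-9-benzyl-4-nonyl-5,14-bis[(2-nitrophenyl)sulfonyl]-1,5,9,14-tetraazacycloheptadec-11-yn-2-one | CCCCCCCCC[C@@H]1CC(=O)NCCCN(S(=O)(=O)c2ccccc2[N+](=O)[O-])CC#CCN(Cc3ccccc3)CCCN1S(=O)(=O)c4ccccc4[N+](=O)[O-] | intermediate
23 | (4R)-9-benzyl-4-nonyl-1,5,9,14-tetraazacycloheptadec-11-yn-2-one | CCCCCCCCC[C@@H]1CC(=O)NCCCNCC#CCN(Cc2ccccc2)CCCN1 | intermediate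
24 | (4R)-9-benzyl-4-nonyl-1,5,9,14-tetraazacycloheptadecan-2-one | CCCCCCCCC[C@@H]1CC(=O)NCCCNCCCCN(Cc2ccccc2)CCCN1 | intermediate
25 | (4R)-4-nonyl-1,5,9,14-tetraazacycloheptadecan-2-one (CNP0360085.1) | CCCCCCCCC[C@@H]1CC(=O)NCCCNCCCCNCCCN1 | target

**Step count**

Total: 16 steps. Longest linear sequence: 12 steps (steps 1–5, 9, 11–16, from (E)-dodec-2-enoic acid); the two side fragments take 3 steps (6–8) and 1 step (10).

**Steps most likely to fail, with fallbacks**

Step 13. Intermolecular Mannich coupling between two chains (oligomerisation) may outrun ring closure, or the terminal alkyne may dimerise oxidatively. The fallback keeps formaldehyde as the source of C10 but makes the Mannich bonds intermolecularly and closes the ring at N5–C6 instead. It sets out from 15. Coupling of 15 with paraformaldehyde and 3-(benzylamino)propan-1-ol 16 (CuBr, dioxane, 70 °C) should give the N9-(3-hydroxypropyl) Mannich base F1, in which the N5 nosyl amide still carries its N–H. An intramolecular Fukuyama–Mitsunobu alkylation (PPh3, DIAD, toluene/THF, slow addition at high dilution) should then join N5 to C6 and give 22, where the route is rejoined.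

Step 15. Hydrogenolysis of the propargylic or allylic C–N bonds (opening the ring) may compete with saturation, or the catalyst may be poisoned by sulfur residues and by the polyamine. The fallback reduces the triple bond without a metal catalyst and before the nosyl groups are removed. It sets out from 22. Diimide reduction (TsNHNH2, NaOAc, DME/H2O, reflux, reagent added in portions), which leaves nitroarenes, sulfonamides and benzylamines alone, should give the saturated bis-nosyl macrocycle F2. Thiophenol and K2CO3 in MeCN then remove both nosyl groups and give 24, where the route is rejoined before step 16.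

Step 11. Alkylation of the α-branched N5 sulfonamide may be sluggish under Mitsunobu conditions, so that the reduced azodicarboxylate is alkylated instead. The fallback replaces the redox condensation by a halide alkylation followed by amination. It sets out from 15. Alkylation with 1-bromo-3-chloropropane (Cs2CO3, DMF, rt to 50 °C), selective for the acidic sulfonamide N–H, should give the N5-(3-chloropropyl) sulfonamide F3. Displacement of chloride by excess benzylamine (NaI, MeCN, 60 °C) should then give 19 directly, so that steps 10 and 12 are not needed and the route is rejoined at the key step.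

**Further compounds**

F1 | step 13 | (3R)-N-[3-[[4-[benzyl(3-hydroxypropyl)amino]but-2-yn-1-yl](2-nitrophenyl)sulfonylamino]propyl]-3-[(2-nitrophenyl)sulfonylamino]dodecanamide | CCCCCCCCC[C@@H](NS(=O)(=O)c1ccccc1[N+](=O)[O-])CC(=O)NCCCN(CC#CCN(CCCO)Cc2ccccc2)S(=O)(=O)c3ccccc3[N+](=O)[O-]
F2 | step 15 | (4R)-9-benzyl-4-nonyl-5,14-bis[(2-nitrophenyl)sulfonyl]-1,5,9,14-tetraazacycloheptadecan-2-one | CCCCCCCCC[C@@H]1CC(=O)NCCCN(S(=O)(=O)c2ccccc2[N+](=O)[O-])CCCCN(Cc3ccccc3)CCCN1S(=O)(=O)c4ccccc4[N+](=O)[O-]
F3 | step 11 | (3R)-3-[(3-chloropropyl)(2-nitrophenyl)sulfonylamino]-N-[3-[(2-nitrophenyl)sulfonyl(prop-2-yn-1-yl)amino]propyl]dodecanamide | CCCCCCCCC[C@@H](N(CCCCl)S(=O)(=O)c1ccccc1[N+](=O)[O-])CC(=O)NCCCN(CC#C)S(=O)(=O)c2ccccc2[N+](=O)[O-]
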